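**Retrosynthetic overview**

- Feature: the cyclohexene ring (C1 carries the aroyl group, C6 the phenyl group). Its only alkene, C3=C4, with the 4-methylpent-3-enyl chain on C4, is read as the trace of a terminal alkyne; C5, C6, C1 and C2 are then a buta-1,3-diene bearing phenyl and an ester on its two inner carbons.
- Aryl ketone: cut between the carbonyl carbon and the trioxygenated benzene ring, giving the trans aldehyde and an aryllithium. The oxygen para to lithium is silylated so that lithiation can only occur between OMe and OMOM, which gives the 2,4-dihydroxy-6-methoxy pattern.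
- Stereocentres: carboxylate-directed asymmetric hydrogenation of the tetrasubstituted C1=C6 enoic acid (sets C6, cis product), then base epimerisation of C1 at the ester stage to trans.
- Ring: cobalt-catalysed [4+2] cycloaddition of methyl 2-methylidene-3-phenylbut-3-enoate with 6-methylhept-5-en-1-yne forms C2–C3 and C4–C5 and closes the cyclohexadiene. It is the only ring built; both benzene rings are bought.
- Precursors: the diene from methyl propiolate and alpha-bromostyrene (hydrostannation, Stille coupling); the enyne from 5-bromo-2-methylpent-2-ene and an acetylide.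

Key step: step 4

Assumption: the sense of induction in step 6 cannot be assigned in advance for this acid; the enantiomer of the ligand that delivers the (1S,6R) acid in a test run is used.

**Route**

Step 1
Reactants: 1 methyl propiolate
Product: 2 methyl 2-(tributylstannyl)prop-2-enoate
Conditions: Bu3SnH, Pd(PPh3)4 (2 mol%), THF, 0 °C to rt
Reagents that add atoms: tributyltin hydride, CCCC[SnH](CCCC)CCCC
Why: Palladium-catalysed hydrostannation (syn addition of Sn–H) of a propiolate should place tin mainly on the carbon alpha to the ester; the minor (E)-beta-stannyl isomer is removed by chromatography.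

Step 2
Reactants: 2 methyl 2-(tributylstannyl)prop-2-enoate, 3 alpha-bromostyrene
Product: 4 methyl 2-methylidene-3-phenylbut-3-enoate
Conditions: Pd(PPh3)4 (5 mol%), CuI (20 mol%), CsF, BHT, DMF, 35 °C; product kept cold and dilute, used at once
Reagents that add atoms: none
Why: Stille cross-coupling with copper and fluoride assistance joins the two sp2 carbons under mild conditions, which matters because 2-alkoxycarbonyl dienes dimerise by Diels–Alder reaction on standing.

Step 3
Reactants: 5 5-bromo-2-methylpent-2-ene
Product: 6 6-methylhept-5-en-1-yne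
Conditions: LiC≡CH·H2NCH2CH2NH2, DMSO, 10 °C to rt; distillation
Reagents that add atoms: lithium acetylide ethylenediamine complex, [Li+].[C-]#C.NCCN
Why: SN2 alkylation of an acetylide by a primary bromide in a dipolar aprotic solvent is a standard route to terminal alkynes.

Step 4
Reactants: 4 methyl 2-methylidene-3-phenylbut-3-enoate, 6 6-methylhept-5-en-1-yne
Product: 7 methyl 4-(4-methylpent-3-en-1-yl)-2-phenylcyclohexa-1,4-diene-1-carboxylate
Conditions: CoBr2(dppe) (10 mol%; dppe = Ph2PCH2CH2PPh2), Zn, ZnI2 (20 mol% each), CH2Cl2, rt, argon; 6 added over 2 h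
Reagents that add atoms: none
Why: Zn reduces CoBr2(dppe) to a monovalent cobalt bisphosphine species and ZnI2 frees coordination sites, so that the s-cis diene and the alkyne bind side by side; oxidative coupling should join the unsubstituted alkyne carbon to the methylene beta to the ester, giving a trivalent cobalt allyl/vinyl metallacycle, and reductive elimination then joins the chain-bearing vinyl carbon to the methylene next to the phenyl-bearing carbon. The closest known reaction type is the neutral cobalt-catalysed Diels–Alder reaction of 2,3-disubstituted butadienes with unactivated terminal alkynes, which gives 1,4-cyclohexadienes. The six-membered ring is closed in the coordination sphere of the metal as a formal [4+2] closure (C2–C3 by oxidative coupling, C4–C5 by reductive elimination, target numbering), and no stereocentre is created. The step needs regioselectivity, chain para to the ester; the ester makes its neighbouring methylene the electrophilic diene terminus and lets the allyl fragment be held as a cobalt enolate, and the bisphosphine ligand is the adjustable element that should reinforce this sense. It also needs chemoselectivity: the trisubstituted alkene of 6 does not compete for the metal, slow addition of 6 limits alkyne trimerisation, and exclusion of oxygen and oxidants keeps the skipped diene from being dehydrogenated to the biaryl.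

Step 5
Reactants: 7 methyl 4-(4-methylpent-3-en-1-yl)-2-phenylcyclohexa-1,4-diene-1-carboxylate
Product: 8 4-(4-methylpent-3-en-1-yl)-2-phenylcyclohexa-1,4-diene-1-carboxylic acid
Conditions: LiOH, THF/MeOH/H2O (degassed), 40 °C; then 1 M HCl, 0 °C, to pH 3
Reagents that add atoms: lithium hydroxide, [Li+].[OH-]
Why: Saponification of the methyl ester frees the carboxyl group needed to direct step 6; mild temperature and oxygen-free solvent are used so that the doubly allylic ring CH2 groups are neither isomerised into conjugation nor oxidised.

Step 6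
Reactants: 8 4-(4-methylpent-3-en-1-yl)-2-phenylcyclohexa-1,4-diene-1-carboxylic acid
Product: 9 (1S,6R)-4-(4-methylpent-3-en-1-yl)-6-phenylcyclohex-3-ene-1-carboxylic acid
Conditions: Ru(OAc)2(BINAP) (2 mol%; whichever enantiomer leads to 9), H2 (50 bar), MeOH, 40 °C
Reagents that add atoms: none
Why: Carboxylate-directed asymmetric hydrogenation of a tetrasubstituted alpha,beta-unsaturated acid: the substrate binds ruthenium as carboxylate, so only the conjugated C1=C6 alkene reaches the metal hydride; syn addition of H2 gives the cis acid and the chiral bisphosphine selects the face that makes C6 (R), while the gamma,delta ring alkene and the chain alkene lack this anchoring and are not reduced by this catalyst class.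

Step 7
Reactants: 9 (1S,6R)-4-(4-methylpent-3-en-1-yl)-6-phenylcyclohex-3-ene-1-carboxylic acid
Product: 10 methyl (1S,6R)-4-(4-methylpent-3-en-1-yl)-6-phenylcyclohex-3-ene-1-carboxylate
Conditions: MeI, K2CO3, DMF, rt
Reagents that add atoms: methyl iodide, CI
Why: O-alkylation of the carboxylate (SN2 on MeI) esterifies without the strong acid that the trisubstituted alkenes would not tolerate.

Step 8
Reactants: 10 methyl (1S,6R)-4-(4-methylpent-3-en-1-yl)-6-phenylcyclohex-3-ene-1-carboxylate
Product: 11 methyl (1R,6R)-4-(4-methylpent-3-en-1-yl)-6-phenylcyclohex-3-ene-1-carboxylate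
Conditions: NaOMe (0.3 equiv), MeOH, 65 °C
Reagents that add atoms: none
Why: Base-mediated epimerisation through the ester enolate should move C1 to the thermodynamically preferred trans isomer, in which ester and phenyl can both be equatorial; C6 has no acidic hydrogen and keeps its configuration, and any residual cis ester is separated and recycled.

Step 9
Reactants: 11 methyl (1R,6R)-4-(4-methylpent-3-en-1-yl)-6-phenylcyclohex-3-ene-1-carboxylate
Product: 12 [(1R,6R)-4-(4-methylpent-3-en-1-yl)-6-phenylcyclohex-3-en-1-yl]methanol
Conditions: LiAlH4, THF, 0 °C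
Reagents that add atoms: none
Why: Hydride reduction of the ester to the primary alcohol leaves the isolated alkenes and both stereocentres untouched.

Step 10
Reactants: 12 [(1R,6R)-4-(4-methylpent-3-en-1-yl)-6-phenylcyclohex-3-en-1-yl]methanol
Product: 13 (1R,6R)-4-(4-methylpent-3-en-1-yl)-6-phenylcyclohex-3-ene-1-carbaldehyde
Conditions: Dess–Martin periodinane, NaHCO3, CH2Cl2, 0 °C to rt
Reagents that add atoms: none
Why: Dess–Martin oxidation under buffered conditions gives the aldehyde without over-oxidation; the trans arrangement at C1 is also the more stable one, so it is not at risk.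

Step 11
Reactants: 14 5-methoxybenzene-1,3-diol (5-methoxyresorcinol)
Product: 15 3-methoxy-5-[(triisopropylsilyl)oxy]phenol
Conditions: 14 (2 equiv), TIPSCl (1 equiv), imidazole, DMF, 0 °C to rt
Reagents that add atoms: triisopropylsilyl chloride, CC(C)[Si](Cl)(C(C)C)C(C)C
Why: Silylation of one hydroxyl of a symmetric diol used in excess is a statistical monoprotection; the bulky silyl ether is chosen because it neither directs lithiation nor allows it at the neighbouring positions.

Step 12
Reactants: 15 3-methoxy-5-[(triisopropylsilyl)oxy]phenol
Product: 16 triisopropyl[3-methoxy-5-(methoxymethoxy)phenoxy]silane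
Conditions: MOMCl, i-Pr2NEt, CH2Cl2, 0 °C to rt
Reagents that add atoms: chloromethyl methyl ether, COCCl
Why: O-alkylation of the phenol installs the MOM acetal, which directs the lithiation of step 13 and is later removed by mild acid.

Step 13
Reactants: 16 triisopropyl[3-methoxy-5-(methoxymethoxy)phenoxy]silane, 13 (1R,6R)-4-(4-methylpent-3-en-1-yl)-6-phenylcyclohex-3-ene-1-carbaldehyde
Product: 18 {2-methoxy-6-(methoxymethoxy)-4-[(triisopropylsilyl)oxy]phenyl}[(1R,6R)-4-(4-methylpent-3-en-1-yl)-6-phenylcyclohex-3-en-1-yl]methanol, via aryllithium 17 (not isolated)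
Conditions: 16 (1.5 equiv), n-BuLi (1.4 equiv), TMEDA, THF, 0 °C; then 13, −78 °C to −30 °C; aq. NH4Cl
Reagents that add atoms: none
Why: Directed ortho-metalation followed by 1,2-addition: the ring hydrogen between OMOM and OMe is the only one flanked by two coordinating groups, while the positions beside the OTIPS group are shielded, so the aryllithium carries the substitution pattern of the target; the new carbinol centre forms without control and is removed in step 14.

Step 14
Reactants: 18 {2-methoxy-6-(methoxymethoxy)-4-[(triisopropylsilyl)oxy]phenyl}[(1R,6R)-4-(4-methylpent-3-en-1-yl)-6-phenylcyclohex-3-en-1-yl]methanol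
Product: 19 {2-methoxy-6-(methoxymethoxy)-4-[(triisopropylsilyl)oxy]phenyl}[(1R,6R)-4-(4-methylpent-3-en-1-yl)-6-phenylcyclohex-3-en-1-yl]methanone
Conditions: Dess–Martin periodinane, NaHCO3, CH2Cl2, rt
Reagents that add atoms: none
Why: Dess–Martin oxidation of the hindered benzylic alcohol gives the aryl ketone, and both carbinol epimers converge on one compound.

Step 15
Reactants: 19 {2-methoxy-6-(methoxymethoxy)-4-[(triisopropylsilyl)oxy]phenyl}[(1R,6R)-4-(4-methylpent-3-en-1-yl)-6-phenylcyclohex-3-en-1-yl]methanone
Product: 20 [4-hydroxy-2-methoxy-6-(methoxymethoxy)phenyl][(1R,6R)-4-(4-methylpent-3-en-1-yl)-6-phenylcyclohex-3-en-1-yl]methanone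
Conditions: Bu4NF, THF, 0 °C; aq. NH4Cl
Reagents that add atoms: none
Why: Fluoride-mediated desilylation cleaves the phenolic Si–O bond and leaves the MOM acetal intact; the basic medium can only drive C1 toward the trans ketone, which is the thermodynamic isomer.

Step 16
Reactants: 20 [4-hydroxy-2-methoxy-6-(methoxymethoxy)phenyl][(1R,6R)-4-(4-methylpent-3-en-1-yl)-6-phenylcyclohex-3-en-1-yl]methanone
Product: 21 (2,4-dihydroxy-6-methoxyphenyl)[(1R,6R)-4-(4-methylpent-3-en-1-yl)-6-phenylcyclohex-3-en-1-yl]methanone
Conditions: 2 M HCl (aq.), MeOH, 40 °C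
Reagents that add atoms: none
Why: Acid-catalysed acetal methanolysis removes the MOM group; a MOM ether ortho to a carbonyl is among the most labile, so dilute acid at mild temperature should suffice and spare the trisubstituted alkenes.

**Compound list**

1 | methyl propiolate | COC(=O)C#C | starting material
2 | methyl 2-(tributylstannyl)prop-2-enoate | CCCC[Sn](CCCC)(CCCC)C(=C)C(=O)OC | intermediate
3 | alpha-bromostyrene, (1-bromoethenyl)benzene | BrC(=C)c1ccccc1 | starting material
4 | methyl 2-methylidene-3-phenylbut-3-enoate | COC(=O)C(=C)C(=C)c1ccccc1 | intermediate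
5 | 5-bromo-2-methylpent-2-ene | CC(C)=CCCBr | starting material
6 | 6-methylhept-5-en-1-yne | C#CCCC=C(C)C | intermediate
7 | methyl 4-(4-methylpent-3-en-1-yl)-2-phenylcyclohexa-1,4-diene-1-carboxylate | COC(=O)C1=C(c2ccccc2)CC(CCC=C(C)C)=CC1 | intermediate
8 | 4-(4-methylpent-3-en-1-yl)-2-phenylcyclohexa-1,4-diene-1-carboxylic acid | OC(=O)C1=C(c2ccccc2)CC(CCC=C(C)C)=CC1 | intermediate
9 | (1S,6R)-4-(4-methylpent-3-en-1-yl)-6-phenylcyclohex-3-ene-1-carboxylic acid (cis) | OC(=O)[C@H]1CC=C(CCC=C(C)C)C[C@H]1c1ccccc1 | intermediate
10 | methyl (1S,6R)-4-(4-methylpent-3-en-1-yl)-6-phenylcyclohex-3-ene-1-carboxylate (cis) | COC(=O)[C@H]1CC=C(CCC=C(C)C)C[C@H]1c1ccccc1 | intermediate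
11 | methyl (1R,6R)-4-(4-methylpent-3-en-1-yl)-6-phenylcyclohex-3-ene-1-carboxylate (trans) | COC(=O)[C@@H]1CC=C(CCC=C(C)C)C[C@H]1c1ccccc1 | intermediate
12 | [(1R,6R)-4-(4-methylpent-3-en-1-yl)-6-phenylcyclohex-3-en-1-yl]methanol | OC[C@@H]1CC=C(CCC=C(C)C)C[C@H]1c1ccccc1 | intermediate
13 | (1R,6R)-4-(4-methylpent-3-en-1-yl)-6-phenylcyclohex-3-ene-1-carbaldehyde | O=C[C@@H]1CC=C(CCC=C(C)C)C[C@H]1c1ccccc1 | intermediate
14 | 5-methoxybenzene-1,3-diol (5-methoxyresorcinol) | COc1cc(O)cc(O)c1 | starting material
15 | 3-methoxy-5-[(triisopropylsilyl)oxy]phenol | COc1cc(O)cc(O[Si](C(C)C)(C(C)C)C(C)C)c1 | intermediate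
16 | triisopropyl[3-methoxy-5-(methoxymethoxy)phenoxy]silane | COCOc1cc(OC)cc(O[Si](C(C)C)(C(C)C)C(C)C)c1 | intermediate
17 | {2-methoxy-6-(methoxymethoxy)-4-[(triisopropylsilyl)oxy]phenyl}lithium | [Li]c1c(OC)cc(O[Si](C(C)C)(C(C)C)C(C)C)cc1OCOC | intermediate (not isolated)
18 | {2-methoxy-6-(methoxymethoxy)-4-[(triisopropylsilyl)oxy]phenyl}[(1R,6R)-4-(4-methylpent-3-en-1-yl)-6-phenylcyclohex-3-en-1-yl]methanol (both carbinol epimers) | COCOc1cc(O[Si](C(C)C)(C(C)C)C(C)C)cc(OC)c1C(O)[C@@H]1CC=C(CCC=C(C)C)C[C@H]1c1ccccc1 | intermediate
19 | {2-methoxy-6-(methoxymethoxy)-4-[(triisopropylsilyl)oxy]phenyl}[(1R,6R)-4-(4-methylpent-3-en-1-yl)-6-phenylcyclohex-3-en-1-yl]methanone | COCOc1cc(O[Si](C(C)C)(C(C)C)C(C)C)cc(OC)c1C(=O)[C@@H]1CC=C(CCC=C(C)C)C[C@H]1c1ccccc1 | intermediate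
20 | [4-hydroxy-2-methoxy-6-(methoxymethoxy)phenyl][(1R,6R)-4-(4-methylpent-3-en-1-yl)-6-phenylcyclohex-3-en-1-yl]methanone | COCOc1cc(O)cc(OC)c1C(=O)[C@@H]1CC=C(CCC=C(C)C)C[C@H]1c1ccccc1 | intermediate
21 | (2,4-dihydroxy-6-methoxyphenyl)[(1R,6R)-4-(4-methylpent-3-en-1-yl)-6-phenylcyclohex-3-en-1-yl]methanone | COc1cc(O)cc(O)c1C(=O)[C@@H]1CC=C(CCC=C(C)C)C[C@H]1c1ccccc1 | target

**Step count and risks**

Total step count: 16. Longest linear sequence: 13 steps (1, 2, 4, 5, 6, 7, 8, 9, 10, 13, 14, 15, 16).

Steps most likely to fail:

1. Step 4. The phenyl and ester groups of the diene may steer the alkyne in opposite directions: a bulky bisphosphine tends to keep the alkyne substituent away from the larger diene substituent (here phenyl), while the electronic bias of the ester points the other way, so regiochemistry can erode or reverse. The acrylate-like diene can also dimerise, the alkyne can trimerise, and the skipped diene can be dehydrogenated. A change of ligand class on cobalt is the first adjustment. The fallback leaves cobalt and diene 4 aside and builds the same skipped diene by a thermal Diels–Alder reaction with the roles of the partners exchanged. It sets out from methyl propiolate 1: Sonogashira coupling with iodobenzene (PdCl2(PPh3)2, CuI, K2CO3, THF, 60 °C) should give methyl 3-phenylprop-2-ynoate F1. F1 is heated with an excess of myrcene (7-methyl-3-methylideneocta-1,6-diene, C=CC(=C)CCC=C(C)C, a commercial terpene) in toluene at about 160 °C in a sealed tube under argon with BHT. A 2-substituted diene is expected to add to the ynoate mainly in the para sense, which is ester 7; the minor meta adduct would be removed by chromatography, and the route is rejoined at 7 before step 5.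

2. Step 6. Hydrogen delivery to the hindered tetrasubstituted alkene may be slow, so that migration of the skipped ring alkene, metal-mediated dehydrogenation to the aromatic acid, over-reduction of the ring alkene or poor facial discrimination can compete. The fallback gives up catalytic asymmetric induction and sets out from ester 7. Mg turnings in MeOH (single-electron conjugate reduction of the beta-aryl enoate; isolated alkenes are inert) should give the ring-saturated ester as a racemic mixture of the cis isomer, methyl rac-(1S,6R)-4-(4-methylpent-3-en-1-yl)-6-phenylcyclohex-3-ene-1-carboxylate F2, and the trans isomer, methyl rac-(1R,6R)-4-(4-methylpent-3-en-1-yl)-6-phenylcyclohex-3-ene-1-carboxylate F3. NaOMe in MeOH converts F2 into F3 as in step 8, and preparative chromatography on a chiral stationary phase separates the enantiomers of F3. The (1R,6R) enantiomer is ester 11, where the route is rejoined before step 9; half of the material is given up.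

3. Step 5. Hydroxide attacks the hindered conjugated ester slowly, and during that time deprotonation of the doubly allylic ring CH2 groups can move the skipped alkene into conjugation; any oxygen then aromatises the ring. The fallback avoids base altogether and sets out from ester 7. i-Bu2AlH (CH2Cl2, −78 °C) reduces the ester to the allylic alcohol [4-(4-methylpent-3-en-1-yl)-2-phenylcyclohexa-1,4-dien-1-yl]methanol F4. Dess–Martin periodinane gives the enal 4-(4-methylpent-3-en-1-yl)-2-phenylcyclohexa-1,4-diene-1-carbaldehyde F5. Pinnick oxidation (NaClO2, NaH2PO4, 2-methylbut-2-ene in large excess, t-BuOH/H2O) then gives acid 8, where the route is rejoined before step 6.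

**Further compounds**

F1 | step 4 | methyl 3-phenylprop-2-ynoate | COC(=O)C#Cc1ccccc1
F2 | step 6 | methyl rac-(1S,6R)-4-(4-methylpent-3-en-1-yl)-6-phenylcyclohex-3-ene-1-carboxylate (racemic cis ester, relative configuration drawn) | COC(=O)[C@H]1CC=C(CCC=C(C)C)C[C@H]1c1ccccc1
F3 | step 6 | methyl rac-(1R,6R)-4-(4-methylpent-3-en-1-yl)-6-phenylcyclohex-3-ene-1-carboxylate (racemic trans ester, relative configuration drawn) | COC(=O)[C@@H]1CC=C(CCC=C(C)C)C[C@H]1c1ccccc1
F4 | step 5 | [4-(4-methylpent-3-en-1-yl)-2-phenylcyclohexa-1,4-dien-1-yl]methanol | OCC1=C(c2ccccc2)CC(CCC=C(C)C)=CC1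
F5 | step 5 | 4-(4-methylpent-3-en-1-yl)-2-phenylcyclohexa-1,4-diene-1-carbaldehyde | O=CC1=C(c2ccccc2)CC(CCC=C(C)C)=CC1
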